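**Assumption:** the target SMILES has no stereocentre and no stereodescriptor, so the compound is treated as one achiral, conformationally mobile macrocycle and no enantiocontrol is needed.

**Retrosynthetic overview** (rings: A = hydroquinone ring, B = para-phenylene, C = catechol ring, D = meta-phenylene)
1. 14 ⇐ 13 (O-demethylation) ⇐ seco-bromide 12: the 18-membered ring is closed last at the ring-B aryl–CH2 bond, by an aryl radical (from Ar–Br) adding anti-Markovnikov to the vinyl group on ring A.
2. 12 ⇐ 10 + 5: the C/D ethano bridge comes from hydroboration of vinylphenol 10 and B-alkyl Suzuki coupling with aryl iodide 5.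
3. 5 and 10 ⇐ Ullmann diaryl ethers from hydroquinone- or catechol-derived phenols and dihalobenzenes; the vinyl groups come from ethyne (ortho-vinylation) and a vinylborate.
4. Ring order: the four benzene rings are bought; the macrocycle is the only ring formed (step 8).

**Route**

Step 1
Reactants: 1 hydroquinone (3 equiv)
Product: 2 4-methoxyphenol
Conditions: MeI (1 equiv), K2CO3, acetone, reflux
Reagents that add atoms: iodomethane, CI
Why: Williamson ether synthesis; the two OH groups are equivalent and the excess of diol holds the reaction at the mono-ether.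

Step 2
Reactants: 2 4-methoxyphenol
Product: 3 2-ethenyl-4-methoxyphenol
Conditions: HC≡CH (1 atm), SnCl4 (1 equiv), Bu3N, PhCl, 100 °C; then KOH, aq. EtOH
Reagents that add atoms: ethyne, C#C
Why: Yamaguchi ortho-vinylation; the phenoxytin species carbostannylates ethyne only ortho to oxygen (both ortho positions equivalent, para blocked) and basic work-up protodestannylates to the vinyl group.

Step 3
Reactants: 3 2-ethenyl-4-methoxyphenol; 4 1,3-diiodobenzene (3 equiv)
Product: 5 2-ethenyl-1-(3-iodophenoxy)-4-methoxybenzene
Conditions: CuI (10 mol %), picolinic acid (20 mol %), K3PO4, DMSO, 80 °C, BHT (cat.), N2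
Reagents that add atoms: none
Why: Ullmann diaryl ether coupling (Cu/picolinic acid tolerates ortho-substituted phenols); excess diiodide gives mono-coupling and the vinyl group is a spectator.

Step 4
Reactants: 6 catechol (3 equiv); 7 1-bromo-4-iodobenzene
Product: 8 2-(4-bromophenoxy)phenol
Conditions: CuI (10 mol %), picolinic acid (20 mol %), K3PO4, DMSO, 80 °C, N2
Reagents that add atoms: none
Why: Ullmann diaryl ether coupling; C–I reacts well before C–Br at 80 °C and excess catechol keeps the second OH free.

Step 5
Reactants: 8 2-(4-bromophenoxy)phenol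
Product: 9 2-(4-bromophenoxy)-4-iodophenol
Conditions: NIS (1.05 equiv), TsOH·H2O (10 mol %), MeCN, 0 °C to rt
Reagents that add atoms: N-iodosuccinimide, O=C1CCC(=O)N1I
Why: electrophilic aromatic iodination; the free OH is the strongest director and iodine enters para to it, while the bromophenoxy ring is deactivated.

Step 6
Reactants: 9 2-(4-bromophenoxy)-4-iodophenol
Product: 10 2-(4-bromophenoxy)-4-ethenylphenol
Conditions: CH2=CHBF3K (1.2 equiv), PdCl2(dppf) (3 mol %), K2CO3, THF/H2O, 60 °C, BHT (cat.)
Reagents that add atoms: potassium vinyltrifluoroborate, [K+].C=C[B-](F)(F)F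
Why: Suzuki–Miyaura (Molander) vinylation; oxidative addition to C–I is much faster than to C–Br at 60 °C, so the ring-B bromide is kept.

Step 7
Reactants: 10 2-(4-bromophenoxy)-4-ethenylphenol; 5 2-ethenyl-1-(3-iodophenoxy)-4-methoxybenzene
Product: 12 2-(4-bromophenoxy)-4-{2-[3-(2-ethenyl-4-methoxyphenoxy)phenyl]ethyl}phenol, via B-alkyl-9-BBN O-borinate 11 (not isolated)
Conditions: 9-BBN (2.05 equiv), THF, 0 °C to rt; then 5 (0.9 equiv), PdCl2(dppf) (5 mol %), aq. K3PO4, DMF, rt to 40 °C
Reagents that add atoms: none
Why: Brown hydroboration (one equiv of 9-BBN is taken by the phenol O–H, the second adds anti-Markovnikov to the vinyl group) followed by B-alkyl Suzuki–Miyaura coupling; all B–H is consumed before 5 is added, and the C–I bond of 5 couples at rt while C–Br and the ring-A vinyl group remain.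

Step 8
Reactants: 12 2-(4-bromophenoxy)-4-{2-[3-(2-ethenyl-4-methoxyphenoxy)phenyl]ethyl}phenol
Product: 13 ring-A methyl ether of the target (18-membered macrocycle)
Conditions: 10-phenylphenothiazine (20 mol %), Bu3N (3 equiv), HCO2H (3 equiv), MeCN (1 mM), 390 nm LEDs, 25 °C
Reagents that add atoms: none
Why: Proposed new method: excited phenothiazine (E* about −2.1 V vs SCE) transfers an electron to the aryl bromide, C–Br cleaves, and the ring-B σ-radical (para to the ether oxygen, so no 1,5-H shift or Pschorr-type closure is within reach) adds to the unsubstituted terminus of the ring-A styrene (about 10^8 M−1 s−1 for the intermolecular case) in an 18-endo mode; the benzylic radical is then reduced by H-transfer from Bu3N•+/formic acid. The closest known reaction types are the intermolecular photoredox anti-Markovnikov hydroarylation of vinylarenes with aryl halides and endo-mode radical macrocyclisations at millimolar dilution.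

Step 9
Reactants: 13 ring-A methyl ether of the target
Product: 14 target macrocycle (CNP0135015.0)
Conditions: BBr3 (4 equiv), CH2Cl2, −78 °C to 0 °C; then H2O
Reagents that add atoms: none
Why: BBr3 O-demethylation of the aryl methyl ether; diaryl ethers and the ethano bridges are inert, and no stereocentre is present.

**Compound list**
1 | hydroquinone (benzene-1,4-diol) | Oc1ccc(O)cc1 | starting material
2 | 4-methoxyphenol | COc1ccc(O)cc1 | intermediate
3 | 2-ethenyl-4-methoxyphenol | COc1ccc(O)c(C=C)c1 | intermediate
4 | 1,3-diiodobenzene | Ic1cccc(I)c1 | starting material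
5 | 2-ethenyl-1-(3-iodophenoxy)-4-methoxybenzene | C=Cc1cc(OC)ccc1Oc1cccc(I)c1 | intermediate
6 | catechol (benzene-1,2-diol) | Oc1ccccc1O | starting material
7 | 1-bromo-4-iodobenzene | Brc1ccc(I)cc1 | starting material
8 | 2-(4-bromophenoxy)phenol | Oc1ccccc1Oc1ccc(Br)cc1 | intermediate
9 | 2-(4-bromophenoxy)-4-iodophenol | Oc1ccc(I)cc1Oc1ccc(Br)cc1 | intermediate
10 | 2-(4-bromophenoxy)-4-ethenylphenol | Oc1ccc(C=C)cc1Oc1ccc(Br)cc1 | intermediate
11 | 9-{2-[3-(4-bromophenoxy)-4-(9-borabicyclo[3.3.1]non-9-yloxy)phenyl]ethyl}-9-borabicyclo[3.3.1]nonane | Brc1ccc(Oc2cc(CCB3C4CCCC3CCC4)ccc2OB2C3CCCC2CCC3)cc1 | intermediate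
12 | 2-(4-bromophenoxy)-4-{2-[3-(2-ethenyl-4-methoxyphenoxy)phenyl]ethyl}phenol | C=Cc1cc(OC)ccc1Oc1cccc(CCc2ccc(O)c(Oc3ccc(Br)cc3)c2)c1 | intermediate
13 | ring-A methyl ether of the target (OMe para to the D–O–A oxygen, free OH on ring C) | COc1ccc2c(c1)CCc1ccc(cc1)Oc1cc(ccc1O)CCc1cccc(c1)O2 | intermediate
14 | target macrocyclic bis(bibenzyl) diol, CNP0135015.0 | Oc1ccc2c(c1)CCc1ccc(cc1)Oc1cc(ccc1O)CCc1cccc(c1)O2 | target

**Totals**
Total step count: 9.
Longest linear sequence: 6 steps (1 → 2 → 3 → 5 → 12 → 13 → 14; the catechol branch 6 → 8 → 9 → 10 → 12 → 13 → 14 is also 6).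

**Three steps most likely to fail, with fallbacks**

Step 8 (radical macrocyclisation). The aryl radical lives for about a microsecond in MeCN, so hydrodebromination can outrun the 18-membered ring closure, and electron transfer to an unactivated aryl bromide at 1 mM is slow. The fallback sets out from 12 and replaces the radical closure by a Pd(0) intramolecular Mizoroki–Heck macrocyclisation (Pd(OAc)2, P(o-tol)3, K2CO3, DMF, 2 mM, 100 °C). This gives the macrocyclic (E)-stilbene methyl ether F1, whose alkene is then saturated with H2 and Pd/C in EtOAc; the route is rejoined at 13.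

Step 7 (hydroboration/B-alkyl Suzuki union). Residual B–H could attack the ring-A vinyl group of 5, and the sp3–sp2 coupling of a phenol-bearing borane may be sluggish. The fallback sets out from 10 and 5 and joins them by a Heck reaction instead: 5 is added slowly to 3 equiv of 10 with Pd(OAc)2, Bu4NCl and NaHCO3 in DMF at 70 °C, where only C–I reacts. This gives the open-chain (E)-stilbene 2-(4-bromophenoxy)-4-[(E)-2-{3-(2-ethenyl-4-methoxyphenoxy)phenyl}ethenyl]phenol F2. F2 is cyclised under the step 8 conditions to the macrocycle with a C/D (E)-ethene bridge F3, and H2 with Pd/C saturates that bridge; the route is rejoined at 13.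

Step 2 (ortho-vinylation with ethyne). The electron-rich vinylphenol may divinylate or oligomerise under SnCl4 at 100 °C. The fallback sets out from 2: bromination with NBS (CH2Cl2, 0 °C) goes ortho to the free OH and gives 2-bromo-4-methoxyphenol F4. Suzuki–Miyaura vinylation of F4 (CH2=CHBF3K, PdCl2(dppf), K2CO3, THF/H2O, 80 °C) rejoins the route at 3.

**Further compounds**
F1 | step 8 | macrocyclic (E)-stilbene (A/B ethene bridge), ring-A methyl ether | COc1ccc2c(c1)/C=C/c1ccc(cc1)Oc1cc(ccc1O)CCc1cccc(c1)O2
F2 | step 7 | 2-(4-bromophenoxy)-4-[(E)-2-{3-(2-ethenyl-4-methoxyphenoxy)phenyl}ethenyl]phenol | C=Cc1cc(OC)ccc1Oc1cccc(/C=C/c2ccc(O)c(Oc3ccc(Br)cc3)c2)c1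
F3 | step 7 | macrocycle with C/D (E)-ethene bridge, ring-A methyl ether | COc1ccc2c(c1)CCc1ccc(cc1)Oc1cc(ccc1O)/C=C/c1cccc(c1)O2
F4 | step 2 | 2-bromo-4-methoxyphenol | COc1ccc(O)c(Br)c1
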